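Both carbocycles are cut in ring B, at C5–C10 and C8–C9. With C11 on C9 held as an ester, C9=C10 is an enoate, the tertiary C8 alcohol is the trace of an aldol acceptor, and the C19 methyl on C5 marks hydrogen addition to a terminal alkene. One Fe(acac)3-mediated hydrogen atom transfer therefore closes ring A by radical addition (C5 to C10) and ring B by aldol addition (C9 to C8), setting C5, C8, C9 and C10. The precursor is an open chain: a tartrate acetonide (C6, C7) bearing a methyl ketone (C8) and an alkene (C5=C19) tied through silyloxy carbon C4 to the enoate. The butenolide is coupled last.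

Key step: step 8

Remark: clerodane numbering (C1 to C20) is used throughout, and β means the face of the decalin that carries the C5 methyl (C19). It is assumed that the antipode of the chiral chromium ligand in step 6 that gives the 4R carbinol is identified in a pilot run with both antipodes.

Step 1
Reactants: 1 dimethyl 2,3-O-isopropylidene-D-tartrate, the (4S,5S) diester
Product: 2 (4S,5S)-N4,N5-dimethoxy-N4,N5,2,2-tetramethyl-1,3-dioxolane-4,5-dicarboxamide (bis-Weinreb amide)
Conditions: MeNH(OMe)·HCl, i-PrMgCl, THF, −20 °C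
Reagents that add atoms: N,O-dimethylhydroxylamine hydrochloride, CNOC.Cl
Why: Aminolysis of both esters by the magnesium amide (Weinreb amide synthesis) is fast at low temperature and should leave the two α-alkoxy stereocentres untouched.

Step 2
Reactants: 2 bis-Weinreb amide
Product: 3 1,1'-[(4S,5S)-2,2-dimethyl-1,3-dioxolane-4,5-diyl]di(ethan-1-one), the C2-symmetric diketone
Conditions: MeMgBr, THF, −10 to 0 °C; aq NH4Cl
Reagents that add atoms: methylmagnesium bromide, C[Mg]Br
Why: Each amide takes up one methyl group to a stable magnesium chelate that releases the ketone only on work-up (Weinreb ketone synthesis), so no tertiary alcohol should form; the new methyls are C17 and C19.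

Step 3
Reactants: 3 diketone
Product: 4 1-[(4S,5S)-5-acetyl-2,2-dimethyl-1,3-dioxolan-4-yl]ethenyl trifluoromethanesulfonate (C5 alkenyl triflate, C8 ketone kept)
Conditions: KN(SiMe3)2 (1.0 equiv) added to 3 and PhNTf2, THF, −78 °C
Reagents that add atoms: N-phenylbis(trifluoromethanesulfonimide), O=S(=O)(N(c1ccccc1)S(=O)(=O)C(F)(F)F)C(F)(F)F
Why: The bulky amide deprotonates a methyl group kinetically and the enolate is O-sulfonylated as it forms (enol triflate synthesis with in situ trapping, which suppresses aldol side reactions); the two ketones are homotopic, so mono-reaction gives a single compound and unreacted 3 can be recycled.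

Step 4
Reactants: 5 3,4-dihydro-2H-pyran; 6 ethyl 2-(triphenylphosphoranylidene)propanoate
Product: 8 ethyl (E)-7-hydroxy-2-methylhept-2-enoate, via tetrahydro-2H-pyran-2-ol 7 (not isolated)
Conditions: 0.2 M aq HCl, rt; extract; then 6, THF, 60 °C
Reagents that add atoms: water, O (its oxygen is held in 7 and leaves with the phosphine oxide; 8 keeps only its hydrogens)
Why: Acid-catalysed hydration of the enol ether gives lactol 7, whose open hydroxy aldehyde form reacts with the stabilised ylide in an E-selective Wittig olefination.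

Step 5
Reactants: 8 hydroxy enoate
Product: 9 ethyl (E)-2-methyl-7-oxohept-2-enoate
Conditions: TEMPO (cat.), PhI(OAc)2, CH2Cl2, rt
Reagents that add atoms: none
Why: Oxoammonium-catalysed oxidation of the primary alcohol stops at the aldehyde and does not touch the enoate.

Step 6
Reactants: 4 alkenyl triflate; 9 aldehyde
Product: 10 ethyl (2E,7R)-8-[(4R,5S)-5-acetyl-2,2-dimethyl-1,3-dioxolan-4-yl]-7-hydroxy-2-methylnona-2,8-dienoate (whole C1 to C11 chain, C4 carbinol R)
Conditions: CrCl2 (4 equiv), NiCl2 (2 mol %), chiral oxazoline–sulfonamide ligand, Et3N, THF, rt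
Reagents that add atoms: none
Why: Zerovalent nickel inserts into the C–OTf bond, the alkenyl group passes to trivalent chromium and adds to the aldehyde (Nozaki–Hiyama–Kishi reaction), which is selective for the aldehyde over ketone and ester; the chiral sulfonamide ligand on chromium should set the temporary C4 carbinol, and the minor epimer is removed by chromatography.

Step 7
Reactants: 10 allylic alcohol
Product: 11 ethyl (2E,7R)-8-[(4R,5S)-5-acetyl-2,2-dimethyl-1,3-dioxolan-4-yl]-7-[(tert-butyldimethylsilyl)oxy]-2-methylnona-2,8-dienoate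
Conditions: TBSCl, imidazole, DMF, rt
Reagents that add atoms: tert-butyldimethylsilyl chloride, CC(C)(C)[Si](C)(C)Cl
Why: Standard silylation of the secondary allylic alcohol; the silyl ether keeps the C4 oxygen from binding iron or the ketone in the next step.

Step 8
Reactants: 11 silyl ether
Product: 13 trans-decalin hydroxy ester (4β-OTBS, 6β,7α-acetonide, 8α-OH, 8β-Me, 9β-Me, 9α-CO2Et, 5β-Me, 10α-H), via ring A ester enolate 12 (not isolated)
Conditions: Fe(acac)3 (0.5 equiv), PhSi(Oi-Pr)H2 (2.5 equiv), i-PrOH (3 equiv), THF (0.01 M), 0 °C to rt, argon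
Reagents that add atoms: none
Why: HFe(acac)2, formed from Fe(acac)3 and the silane, gives a hydrogen atom to C19 of the 1,1-disubstituted alkene, and the tertiary C5 radical adds 6-exo-trig to C10 of the enoate to close ring A; divalent iron then reduces the C9 radical to the Fe(acac)2-bound enolate 12, which closes ring B by a 6-(enolexo)-exo-trig aldol addition to the C8 ketone. The closest known reaction type is the metal-hydride hydrogen-atom-transfer radical conjugate addition whose enolate is captured by an aldol reaction (radical–polar crossover annulation). C5 and C10 are fixed in a chair transition state of ring A that keeps the 4R silyloxy group, the dioxolanyl carbon C6 and the enoate equatorial and only the small C19 methyl axial, the radical reacting on the face anti to the C6–O bond, so C6 and C9 become trans. C9 is fixed because the enolate avoids allylic strain by placing H10 in its plane and the tethered ketone can reach only the face on the side of C5, which leaves the C20 methyl axial and anti to H10. C8 is fixed by a closed metal-bridged chair in which the C17 methyl is equatorial and the carbonyl oxygen axial, cis to C11 and O7. The step needs hydrogen transfer to the right alkene, ring closure faster than reduction of the C5 radical and aldol closure faster than protonation of 12, and these are secured by the electron-poor character of the enoate, its singly substituted β-carbon, the activated α-alkoxy ketone and the trans-dioxolane, which holds the C5 and C8 arms close and permits only the chair with O6 and O7 equatorial.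

Step 9
Reactants: 13 trans-decalin hydroxy ester
Product: 14 4β,8α-diol (6β,7α-acetonide, 9α-CO2Et)
Conditions: HF·pyridine, pyridine, THF, 0 °C to rt
Reagents that add atoms: none
Why: Fluoride cleaves the Si–O bond under buffered, non-basic conditions, so the β-hydroxy ester at C8/C9 never meets an alkoxide-forming base (no retro-aldol) and the acetonide should survive.

Step 10
Reactants: 14 diol
Product: 15 C4 ketone with free 8α-hydroxyl
Conditions: Dess–Martin periodinane, pyridine, CH2Cl2, 0 °C to rt
Reagents that add atoms: none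
Why: Dess–Martin oxidation of the only secondary alcohol; the tertiary C8 hydroxyl cannot be oxidised.

Step 11
Reactants: 15 hydroxy ketone
Product: 16 C4 ketone 8α-triethylsilyl ether
Conditions: Et3SiOTf, 2,6-lutidine, CH2Cl2, −78 to 0 °C
Reagents that add atoms: triethylsilyl trifluoromethanesulfonate, CC[Si](CC)(CC)OS(=O)(=O)C(F)(F)F
Why: A silyl triflate with a hindered pyridine base silylates even the axial tertiary C8 hydroxyl, which blocks retro-aldol cleavage of the C8–C9 bond under the strong base of the next step.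

Step 12
Reactants: 16 silylated ketone
Product: 17 C3-ene C4 enol triflate
Conditions: KN(SiMe3)2, PhNTf2, THF, −78 °C
Reagents that add atoms: N-phenylbis(trifluoromethanesulfonimide), O=S(=O)(N(c1ccccc1)S(=O)(=O)C(F)(F)F)C(F)(F)F
Why: Because C5 is quaternary the C4 ketone can enolise only toward C3, and the enolate is trapped on oxygen (enol triflate synthesis), which fixes the C3,C4 alkene position.

Step 13
Reactants: 17 enol triflate
Product: 18 decalin ester with the C3,C4 methyl alkene (C18 installed), 8α-OTES, 6β,7α-acetonide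
Conditions: MeZnCl, Pd(PPh3)4 (5 mol %), THF, 50 °C
Reagents that add atoms: methylzinc chloride, C[Zn]Cl
Why: Negishi cross-coupling of the alkenyl triflate installs C18, and the organozinc reagent does not attack the hindered ester.

Step 14
Reactants: 18 ester
Product: 19 C11 primary alcohol
Conditions: LiAlH4, Et2O, 0 °C to rt
Reagents that add atoms: none
Why: Hydride reduction of the neopentyl ester; silyl ether, acetonide and trisubstituted alkene are inert to LiAlH4.

Step 15
Reactants: 19 alcohol
Product: 20 C11 aldehyde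
Conditions: Dess–Martin periodinane, pyridine, CH2Cl2, rt
Reagents that add atoms: none
Why: Dess–Martin oxidation gives an aldehyde that has no α-hydrogen and so cannot epimerise or enolise.

Step 16
Reactants: 20 aldehyde
Product: 21 (E)-C11,C12-alkenyl pinacol boronate
Conditions: CrCl2 (8 equiv), LiI (additive), Cl2CHB(pin), THF, rt
Reagents that add atoms: 2-(dichloromethyl)-4,4,5,5-tetramethyl-1,3,2-dioxaborolane, ClC(Cl)B1OC(C)(C)C(C)(C)O1
Why: Takai–Utimoto boryl olefination: divalent chromium turns the dihalomethylboronate into a geminal dichromium reagent that adds to the aldehyde and eliminates to the E-alkenyl boronate, C12 coming from the reagent.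

Step 17
Reactants: 21 alkenyl boronate; 22 4-bromofuran-2(5H)-one
Product: 23 dienyl butenolide with 6β,7α-acetonide and 8α-OTES (full skeleton)
Conditions: PdCl2(dppf) (5 mol %), K3PO4, THF/H2O, 40 °C
Reagents that add atoms: none
Why: Suzuki–Miyaura coupling of the alkenyl boronate with the vinylogous acyl bromide forms C12–C13 with retention of the E geometry under a mild base that the butenolide tolerates.

Step 18
Reactants: 23 protected dienyl butenolide
Product: 25 7α,8α-acetonide 6β-alcohol, via 6,7,8-triol 24 (not isolated)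
Conditions: TsOH·H2O (cat.), MeOH, rt; evaporate; then Me2C(OMe)2, acetone, rt
Reagents that add atoms: 2,2-dimethoxypropane, COC(C)(C)OC
Why: Acid methanolysis removes the silyl ether and the strained trans-fused acetonide, and acid-catalysed ketalisation of triol 24 should then take only the cis 7,8-diol, because a cis-fused dioxolane is strongly favoured over a trans-fused one, which frees the C6 hydroxyl alone.

Step 19
Reactants: 25 C6 alcohol
Product: 26 6β-acetate 7α,8α-acetonide
Conditions: Ac2O, DMAP, pyridine, CH2Cl2, rt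
Reagents that add atoms: acetic anhydride, CC(=O)OC(C)=O
Why: DMAP-catalysed acetylation (nucleophilic catalysis) of the only free hydroxyl.

Step 20
Reactants: 26 acetate acetonide
Product: 27 6β-acetate 7α,8α-diol
Conditions: AcOH/H2O (4:1), 45 °C
Reagents that add atoms: none
Why: Mild acid hydrolysis of the acetonide; acetate, butenolide and alkenes are stable, and acyl migration between the trans-diequatorial C6 and C7 oxygens is slow in acid.

Step 21
Reactants: 27 diol
Product: 28 CNP0207114.1, (5R,6R,7S,8R,9R,10S)-6-acetoxy-8-hydroxy-7-(2-methylpropanoyloxy)cleroda-3,11E,13-trien-15,16-olide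
Conditions: (i-PrCO)2O, DMAP, pyridine, CH2Cl2, rt
Reagents that add atoms: isobutyric anhydride, CC(C)C(=O)OC(=O)C(C)C
Why: DMAP-catalysed acylation takes the secondary C7 hydroxyl and leaves the tertiary C8 hydroxyl free.

Compound list

1 | dimethyl 2,3-O-isopropylidene-D-tartrate, (4S,5S) | COC(=O)[C@H]1OC(C)(C)O[C@@H]1C(=O)OC | starting material
2 | (4S,5S)-N4,N5-dimethoxy-N4,N5,2,2-tetramethyl-1,3-dioxolane-4,5-dicarboxamide | CON(C)C(=O)[C@H]1OC(C)(C)O[C@@H]1C(=O)N(C)OC | intermediate
3 | (4S,5S)-4,5-diacetyl-2,2-dimethyl-1,3-dioxolane | CC(=O)[C@H]1OC(C)(C)O[C@@H]1C(C)=O | intermediate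
4 | 1-[(4S,5S)-5-acetyl-2,2-dimethyl-1,3-dioxolan-4-yl]ethenyl trifluoromethanesulfonate | CC(=O)[C@H]1OC(C)(C)O[C@@H]1C(=C)OS(=O)(=O)C(F)(F)F | intermediate
5 | 3,4-dihydro-2H-pyran | C1CC=COC1 | starting material
6 | ethyl 2-(triphenylphosphoranylidene)propanoate | CCOC(=O)C(C)=P(c1ccccc1)(c1ccccc1)c1ccccc1 | starting material
7 | tetrahydro-2H-pyran-2-ol (racemic lactol, not isolated) | OC1CCCCO1 | intermediate
8 | ethyl (E)-7-hydroxy-2-methylhept-2-enoate | OCCCC/C=C(\C)C(=O)OCC | intermediate
9 | ethyl (E)-2-methyl-7-oxohept-2-enoate | O=CCCC/C=C(\C)C(=O)OCC | intermediate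
10 | ethyl (2E,7R)-8-[(4R,5S)-5-acetyl-2,2-dimethyl-1,3-dioxolan-4-yl]-7-hydroxy-2-methylnona-2,8-dienoate | CC(=O)[C@H]1OC(C)(C)O[C@@H]1C(=C)[C@H](O)CCC/C=C(\C)C(=O)OCC | intermediate
11 | 7-O-tert-butyldimethylsilyl ether of 10 (bicyclisation precursor) | CC(=O)[C@H]1OC(C)(C)O[C@@H]1C(=C)[C@H](O[Si](C)(C)C(C)(C)C)CCC/C=C(\C)C(=O)OCC | intermediate
12 | ring A ester enolate (ring A closed, C8 ketone still open; drawn as the free enolate, bound to Fe(acac)2 in the flask; not isolated) | CC(=O)[C@H]1OC(C)(C)O[C@@H]1[C@@]2(C)[C@H](O[Si](C)(C)C(C)(C)C)CCC[C@@H]2C(C)=C([O-])OCC | intermediate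
13 | trans-decalin hydroxy ester: 4β-OTBS, 6β,7α-acetonide, 8α-OH, 8β-Me, 9β-Me, 9α-CO2Et, 5β-Me, 10α-H | CC1(C)O[C@H]2[C@H](O1)[C@](C)(O)[C@](C)(C(=O)OCC)[C@H]3CCC[C@@H](O[Si](C)(C)C(C)(C)C)[C@]23C | intermediate
14 | 4β,8α-diol of the decalin ester | CC1(C)O[C@H]2[C@H](O1)[C@](C)(O)[C@](C)(C(=O)OCC)[C@H]3CCC[C@@H](O)[C@]23C | intermediate
15 | C4 ketone, 8α-hydroxyl free | CC1(C)O[C@H]2[C@H](O1)[C@](C)(O)[C@](C)(C(=O)OCC)[C@H]3CCCC(=O)[C@]23C | intermediate
16 | C4 ketone, 8α-triethylsilyl ether | CC1(C)O[C@H]2[C@H](O1)[C@](C)(O[Si](CC)(CC)CC)[C@](C)(C(=O)OCC)[C@H]3CCCC(=O)[C@]23C | intermediate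
17 | C3-ene C4 enol triflate | CC1(C)O[C@H]2[C@H](O1)[C@](C)(O[Si](CC)(CC)CC)[C@](C)(C(=O)OCC)[C@H]3CCC=C(OS(=O)(=O)C(F)(F)F)[C@]23C | intermediate
18 | decalin ester with C3,C4 methyl alkene, 8α-OTES | CC1(C)O[C@H]2[C@H](O1)[C@](C)(O[Si](CC)(CC)CC)[C@](C)(C(=O)OCC)[C@H]3CCC=C(C)[C@]23C | intermediate
19 | C11 primary alcohol | CC1(C)O[C@H]2[C@H](O1)[C@](C)(O[Si](CC)(CC)CC)[C@](C)(CO)[C@H]3CCC=C(C)[C@]23C | intermediate
20 | C11 aldehyde | CC1(C)O[C@H]2[C@H](O1)[C@](C)(O[Si](CC)(CC)CC)[C@](C)(C=O)[C@H]3CCC=C(C)[C@]23C | intermediate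
21 | (E)-C11,C12-alkenyl pinacol boronate | CC1(C)O[C@H]2[C@H](O1)[C@](C)(O[Si](CC)(CC)CC)[C@](C)(/C=C/B4OC(C)(C)C(C)(C)O4)[C@H]3CCC=C(C)[C@]23C | intermediate
22 | 4-bromofuran-2(5H)-one | BrC1=CC(=O)OC1 | starting material
23 | dienyl butenolide, 6β,7α-acetonide, 8α-OTES | CC1(C)O[C@H]2[C@H](O1)[C@](C)(O[Si](CC)(CC)CC)[C@](C)(/C=C/C4=CC(=O)OC4)[C@H]3CCC=C(C)[C@]23C | intermediate
24 | 6β,7α,8α-triol (not isolated) | O[C@H]1[C@H](O)[C@](C)(O)[C@](C)(/C=C/C2=CC(=O)OC2)[C@H]2CCC=C(C)[C@]12C | intermediate
25 | 7α,8α-acetonide 6β-alcohol | O[C@H]1[C@@H]2OC(C)(C)O[C@]2(C)[C@](C)(/C=C/C3=CC(=O)OC3)[C@H]3CCC=C(C)[C@]13C | intermediate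
26 | 6β-acetate 7α,8α-acetonide | CC(=O)O[C@H]1[C@@H]2OC(C)(C)O[C@]2(C)[C@](C)(/C=C/C3=CC(=O)OC3)[C@H]3CCC=C(C)[C@]13C | intermediate
27 | 6β-acetate 7α,8α-diol | CC(=O)O[C@H]1[C@H](O)[C@](C)(O)[C@](C)(/C=C/C2=CC(=O)OC2)[C@H]2CCC=C(C)[C@]12C | intermediate
28 | CNP0207114.1, (5R,6R,7S,8R,9R,10S) | CC(=O)O[C@H]1[C@H](OC(=O)C(C)C)[C@](C)(O)[C@](C)(/C=C/C2=CC(=O)OC2)[C@H]2CCC=C(C)[C@]12C | target

Total step count: 21

Longest linear sequence: 19 steps (steps 1 to 3, then 6 to 21, from compound 1). The branch from compound 5 (steps 4 and 5) joins at step 6.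

Steps most likely to fail

Step 8. The C9 radical or enolate 12 may be quenched by hydrogen or proton before it reaches the C8 ketone. The C5 radical may also be reduced, or may take a hydrogen from allylic C1, before ring A closes, and the ester enolate may be too sluggish for the strained ring B closure. The fallback moves to an enal acceptor, which is a faster radical acceptor and the best-precedented acceptor class for this crossover bicyclisation. It sets out from compound 11: i-Bu2AlH (CH2Cl2, −78 °C) reduces ester and ketone to the allylic diol F1, and Dess–Martin periodinane re-oxidises both carbinols to the keto enal F2. The same Fe(acac)3/silane conditions should then give the bicyclic hydroxy aldehyde F3. Pinnick oxidation (NaClO2, NaH2PO4, 2-methyl-2-butene) gives the hydroxy acid F4, and alkylation of its carboxylate (EtI, K2CO3, DMF) comes back to the route at compound 13.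

Step 6. Ligand control at C4 may be too weak, or the chiral chromium complex may couple sluggishly, so that the wanted 4R carbinol is not formed cleanly. Because C4 steers the chair of step 8, the epimer cannot be carried on. The fallback sets out from compounds 4 and 9 with an achiral coupling (CrCl2, NiCl2 cat., DMF), which gives both C4 epimers; the (7S)-epimer F5 is separated by chromatography. Mitsunobu reaction of F5 (4-nitrobenzoic acid, PPh3, diisopropyl azodicarboxylate, THF) inverts C4 to the 4-nitrobenzoate F6, and mild ethanolysis (K2CO3, EtOH, 0 °C) comes back to the route at compound 10.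

Step 16. The geminal dichromium reagent may add too slowly to the neopentyl aldehyde, which sits between the quaternary C9 and the silyloxy-bearing C8, so that reduction or pinacol coupling of the aldehyde takes over. The fallback sets out from compound 20: Ohira–Bestmann homologation (dimethyl (1-diazo-2-oxopropyl)phosphonate, K2CO3, MeOH) gives the terminal alkyne F7. Syn hydroboration of F7 with pinacolborane and Cp2ZrHCl (cat.) comes back to the route at compound 21 with the E geometry; the trisubstituted C3,C4 alkene is not expected to react.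

Further compounds

F1 | step 8 | (2E,7R)-7-[(tert-butyldimethylsilyl)oxy]-8-[(4R,5R)-5-(1-hydroxyethyl)-2,2-dimethyl-1,3-dioxolan-4-yl]-2-methylnona-2,8-dien-1-ol (both epimers at the new carbinol) | CC(O)[C@H]1OC(C)(C)O[C@@H]1C(=C)[C@H](O[Si](C)(C)C(C)(C)C)CCC/C=C(\C)CO
F2 | step 8 | (2E,7R)-8-[(4R,5S)-5-acetyl-2,2-dimethyl-1,3-dioxolan-4-yl]-7-[(tert-butyldimethylsilyl)oxy]-2-methylnona-2,8-dienal | CC(=O)[C@H]1OC(C)(C)O[C@@H]1C(=C)[C@H](O[Si](C)(C)C(C)(C)C)CCC/C=C(\C)C=O
F3 | step 8 | C11 aldehyde analogue of 13 (4β-OTBS, 6β,7α-acetonide, 8α-OH, 9α-CHO) | CC1(C)O[C@H]2[C@H](O1)[C@](C)(O)[C@](C)(C=O)[C@H]3CCC[C@@H](O[Si](C)(C)C(C)(C)C)[C@]23C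
F4 | step 8 | C11 carboxylic acid analogue of 13 | CC1(C)O[C@H]2[C@H](O1)[C@](C)(O)[C@](C)(C(=O)O)[C@H]3CCC[C@@H](O[Si](C)(C)C(C)(C)C)[C@]23C
F5 | step 6 | ethyl (2E,7S)-8-[(4R,5S)-5-acetyl-2,2-dimethyl-1,3-dioxolan-4-yl]-7-hydroxy-2-methylnona-2,8-dienoate (C4 epimer of 10) | CC(=O)[C@H]1OC(C)(C)O[C@@H]1C(=C)[C@@H](O)CCC/C=C(\C)C(=O)OCC
F6 | step 6 | 7-O-(4-nitrobenzoyl) derivative of 10 (7R) | CC(=O)[C@H]1OC(C)(C)O[C@@H]1C(=C)[C@H](OC(=O)c1ccc(cc1)[N+](=O)[O-])CCC/C=C(\C)C(=O)OCC
F7 | step 16 | C9 ethynyl decalin (C11,C12 alkyne, 8α-OTES, 6β,7α-acetonide, C3,C4 methyl alkene) | CC1(C)O[C@H]2[C@H](O1)[C@](C)(O[Si](CC)(CC)CC)[C@](C)(C#C)[C@H]3CCC=C(C)[C@]23C
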